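## Structural features

The target 21 has one ring, a tetrahydrofuran made of O1, C6, C7, C8 and C9 (carbons counted along the C19 chain from the pentyl end). It carries pentyl on C6, a dodecanoyloxy group on C7 and, on C9, a 1-hydroxydec-9-enyl chain (carbinol C10, then C11–C19 ending in the C18=C19 vinyl group). There are four stereocentres: C6 and C7 are ring neighbours with pentyl and acyloxy cis (6S,7S), C9 lies across the ring oxygen with its chain trans to pentyl (9R), and the exocyclic carbinol C10 is threo to C9 (10R). The fragile groups are the secondary ester, which can hydrolyse or shift to a free neighbouring hydroxyl, and the monosubstituted alkene, which rules out hydrogenation and unselective electrophiles once it is in place. The difficulty is twofold: O7 (acylated) and O10 (free) must end up differentiated, and the trans relation across O1 must be set together with the threo O1–C9/C10–OH pair. That vicinal threo pair is the pattern left by syn delivery of two oxygens to an E C9=C10 alkene, and the oxygen on C6 is bishomoallylic to that alkene and can carry the metal that delivers them. Because the ring closure consumes the C6 hydroxyl and creates the C10 hydroxyl, a precursor that already bears the laurate on O7 needs no protection at O10 and gives 21 in the ring-forming step itself.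

## Logic of the disconnections

21 to 18. The O1–C9 and C10–O bonds are cut together. The two oxygens are vicinal and threo, and one is tied to C6 through the ring, so both can come from one oxo-metal unit held on O6. This removes the ring and the C9 and C10 stereocentres; 18 is acyclic with only C6 and C7 stereogenic. The forward step, through 19 and 20, must add suprafacially, place C10 trans to the pentyl group, react only at C9=C10 and spare the ester and C18=C19.

18 to 17, then to 15 and 16. The O6–H bond is traced back to an O6–Si bond and the acyl–O7 bond is cut. Acylation is placed before ring closure because O7 is then the only free hydroxyl; after ring closure O7 would have to be told apart from O10 at a cost of four steps. An acyloxy group on C7 is also a poorer ligand for rhenium, and less acid-labile, than a methoxymethyl ether in that position. The gain is a differentiated diol derivative and a commercial acid. The release of O6 from 17 must not move the acyl group from O7 to O6.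

15 to 14. The O7–H bond is traced back to the O7–CH2 bond of a methoxymethyl acetal. The acetal is there because the reaction that sets C6 and C7 delivers it, so 14 holds the two oxygens in differently masked form. The forward step must cleave the acetal without loss of the silyl ether and without touching either alkene.

14 to 9 and 12. The C9=C10 double bond is cut. It lies near the middle of the chain and its C10 side is achiral. The C19 skeleton falls into a C9 aldehyde that holds both stereocentres and a C10 sulfone. The olefination, through 13, must be highly E-selective, because the geometry becomes the C9/C10 relative configuration, and must not eliminate the C7 oxygen from 9.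

12 to 11 to 10. The two S=O bonds and then the C10–S bond are cut. Sulfur is introduced directly at the alcohol, which avoids a halide intermediate and ends at a commercial alkenol. The oxidation at sulfur must not epoxidise the alkene.

9 to 8 to 6 to 5. The C9=O bond is traced back to C9–OH, the C9–O bond to the C8=C9 alkene (through 7), and the O6–Si bond is cut. The vinyl group left by the C–C bond formation is oxidised at its terminus to reach the olefination site. This leads back to 5, which has nine carbons and both stereocentres. The forward steps need anti-Markovnikov hydroboration and an oxidation mild enough for a β-alkoxy aldehyde.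

5 to 1 and 2. The C6–C7 bond is cut. It joins the two stereocentres, so one reaction creates both and leaves the oxygens differentiated from the outset (free on C6, acetal on C7). The gain is two achiral commercial compounds. The forward step needs Z geometry of the oxyallyl unit in 3 and 4 for the syn pair, and control of the absolute sense by the chiral boron ligands.

## Other disconnections considered

Alternative 1: The cut removes the O1–C6 bond, the C4–C5 bond and the acyl–O7 bond of a temporary lactone. It leads back to (3S,5R,6R)-6-[(4-methoxybenzyl)oxy]pentadeca-1,14-diene-3,5-diol A1, in which C5=C6 is a vinyl group and C7, C9 and C10 already carry their oxygens.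
- Forward step (PdCl2 cat., CuCl2, NaOAc, AcOH, CO at 1 atm): divalent palladium would activate the vinyl group, O9 would attack C6 in a 5-exo closure, CO would insert into the C5–Pd bond and O7 would trap the acylpalladium. This would give the cis-fused lactone (3aS,5R,6aS)-5-{(1R)-1-[(4-methoxybenzyl)oxy]dec-9-en-1-yl}tetrahydrofuro[3,2-b]furan-2(3H)-one A2, while CuCl2 returns zerovalent palladium to the divalent state.
- In its favour: C6 is tied cis to O7 by the geometry of the bicycle, so the ring configuration does not rest on a transition-state preference. On this point it is better than the chosen plan. In telling O7 from O10 (lactone against ether) it is its equal.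
- Against it here: C7, C9 and C10 must all be set beforehand. C1–C3 are missing, so the lactone carbon C4 has to be reduced, activated and coupled with a propyl unit before O7 can be acylated and the benzyl-type ether removed. A1 holds two monosubstituted alkenes, and the remote one is open to palladium-mediated oxidation or carbonylation. CO and stoichiometric copper are needed.
- Comparison: the key step forms one ring bond and one C–C bond but only one stereocentre, against a ring and two stereocentres. It proceeds by anti oxypalladation and carbonylation, against syn transfer of two oxygens. About five operations follow it, where the chosen key step is the last step.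

Alternative 2: The cut first replaces the C7–O ester bond by a C7–I bond of opposite configuration, then removes O1–C6 and C7–I together. It leads back to the E homoallylic alcohol (6E,9R,10R)-10-[(tert-butyldiphenylsilyl)oxy]nonadeca-6,18-dien-9-ol A3.
- Forward step (I2, NaHCO3, MeCN, 0 °C): an iodonium ion on C6=C7 would be opened by O9 at C6 in a 5-endo closure. Anti addition to the E alkene should give tert-butyl{[(6S,7R,9R,10R)-6,9-epoxy-7-iodononadec-18-en-10-yl]oxy}diphenylsilane A4. Cesium dodecanoate would then have to displace iodide with inversion before desilylation.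
- In its favour: iodine is cheap and no metal is needed, which is better than stoichiometric rhenium. The step creates a ring and two stereocentres from alkene geometry, the equal of the chosen plan. O7 never needs a protecting group, which is better than the acetal-to-ester exchange of the chosen route.
- Against it here: the C7 configuration would finally depend on an SN2 reaction at a secondary ring iodide, and the face open to the nucleophile is the one shielded by the cis pentyl group. E2 elimination to a dihydrofuran is the likely competitor. The 5-endo closure is slower than a 5-exo one, and iodine can add reversibly to C18=C19.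
- Comparison: both plans reach the same net syn result, by anti addition plus inversion here and by direct syn addition there. The alternative needs two steps after its key step against none, with precursors of similar length. The plans are close in length and differ mainly in where the risk lies.

Alternative 3: The cut traces the O1–C9 bond back to an O1–C10 bond, that is, to the six-membered enol ether (2S,3S)-3-(methoxymethoxy)-6-(non-8-en-1-yl)-2-pentyl-3,4-dihydro-2H-pyran A5, with C10 appearing as a ketone in the product.
- Forward step (PhI(OH)OTs, trivalent iodine; MeCN–H2O, 0 °C): the reagent would attack the enol ether at C9, water would add to the C10 oxocarbenium ion, and the ring oxygen would shift from C10 to C9 with loss of iodobenzene. The ring would contract to 1-[(2R,4S,5S)-4-(methoxymethoxy)-5-pentyloxolan-2-yl]dec-9-en-1-one A6.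
- In its favour: no metal is used and no E-selective olefination is needed, because C10 is set later by hydride reduction. On independence from alkene geometry it is better than the chosen plan. The ketone level keeps O10 distinct from O7, which is equal.
- Against it here: C9 depends on the facial selectivity of iodine attack on a half-chair whose substituents sit on C6 and C7, remote from C9. C10 needs a separate Felkin–Anh-controlled reduction, for example with LiBH(s-Bu)3. Solvent capture without migration would give α-oxygenated by-products. The acetal on O7 must still be exchanged for the laurate with O10 masked.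
- Comparison: one stereocentre per step over two stereo-determining steps, against two stereocentres in one step. A cationic 1,2-shift, against a syn addition. At least five steps after A6, against none after the chosen key step.

Key step: step 11

Remarks on the chemistry:
- Atom labels C1–C19 refer to the C19 chain of 21 counted from the pentyl end and are kept for all intermediates.
- Assumption for step 1: the isopinocampheyl groups of the (−)-α-pinene series, from (+)-Ipc2BOMe, direct addition to the Re face of 1, as they do for unbranched aliphatic aldehydes.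

## Steps

Step 1
Reactants: 1 hexanal; 2 allyl methoxymethyl ether
Product: 5 (3S,4S)-3-(methoxymethoxy)non-1-en-4-ol, via (Z)-3-(methoxymethoxy)allyllithium 3 (not isolated), via (Z)-3-(methoxymethoxy)allylbis(isopinocampheyl)borane 4 (not isolated)
Conditions: 2, s-BuLi, THF, −78 °C; (+)-Ipc2BOMe, −78 °C; BF3·OEt2; then 1, −78 °C; NaOH, H2O2, rt
Reagents that add atoms: none
Why: Deprotonation of 2 gives the internally chelated Z oxyallyl anion 3, and the derived borane 4 adds to 1 through a closed chair transition state (asymmetric γ-alkoxyallylboration), so the Z geometry gives the syn C6/C7 pair. The isopinocampheyl groups of the (−)-α-pinene series direct the allyl unit to the Re face of 1, which sets 6S and with it 7S.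

Step 2
Reactants: 5 (3S,4S)-3-(methoxymethoxy)non-1-en-4-ol
Product: 6 tert-butyl{[(3S,4S)-3-(methoxymethoxy)non-1-en-4-yl]oxy}dimethylsilane
Conditions: t-BuMe2SiCl, imidazole, DMAP (cat.), DMF, rt
Reagents that add atoms: tert-butyldimethylsilyl chloride, CC(C)(C)[Si](C)(C)Cl
Why: Silylation of a secondary alcohol under nucleophilic catalysis; the silyl ether masks O6 against the borane, the oxidant and the amide base to come and can be kept while the acetal on O7 is cleaved. No stereocentre is touched.

Step 3
Reactants: 6 tert-butyl{[(3S,4S)-3-(methoxymethoxy)non-1-en-4-yl]oxy}dimethylsilane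
Product: 8 (3S,4S)-4-[(tert-butyldimethylsilyl)oxy]-3-(methoxymethoxy)nonan-1-ol, via B-alkyl-9-borabicyclo[3.3.1]nonane 7 (not isolated)
Conditions: 9-BBN, THF, 0 °C → rt; NaOH, H2O2, 0 °C → rt
Reagents that add atoms: hydrogen peroxide, OO
Why: Hydroboration–oxidation; the bulky dialkylborane places boron on the terminal carbon C9 of the monosubstituted alkene, away from the allylic oxygen, and oxidation replaces boron by hydroxyl. No new stereocentre is formed.

Step 4
Reactants: 8 (3S,4S)-4-[(tert-butyldimethylsilyl)oxy]-3-(methoxymethoxy)nonan-1-ol
Product: 9 (3S,4S)-4-[(tert-butyldimethylsilyl)oxy]-3-(methoxymethoxy)nonanal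
Conditions: Dess–Martin periodinane, CH2Cl2, 0 °C → rt
Reagents that add atoms: none
Why: Dess–Martin oxidation of a primary alcohol stops at the aldehyde under near-neutral conditions, which avoids β-elimination of the C7 oxygen. The aldehyde should be used directly.

Step 5
Reactants: 10 dec-9-en-1-ol
Product: 11 5-(dec-9-en-1-ylsulfanyl)-1-phenyl-1H-tetrazole
Conditions: 1-phenyl-1H-tetrazole-5-thiol, PPh3, DIAD, THF, 0 °C → rt
Reagents that add atoms: 1-phenyl-1H-tetrazole-5-thiol, Sc1nnnn1-c1ccccc1
Why: Mitsunobu thioetherification; the acidic thiol displaces the activated primary alcohol at an unhindered carbon.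

Step 6
Reactants: 11 5-(dec-9-en-1-ylsulfanyl)-1-phenyl-1H-tetrazole
Product: 12 5-(dec-9-en-1-ylsulfonyl)-1-phenyl-1H-tetrazole
Conditions: (NH4)6Mo7O24·4H2O (cat.), H2O2 (30% aq.), EtOH, 0 °C → rt
Reagents that add atoms: hydrogen peroxide, OO
Why: Molybdate-catalysed oxidation of a sulfide to the sulfone; the peroxomolybdate oxidant is selective for sulfur and should not epoxidise an isolated monosubstituted alkene.

Step 7
Reactants: 12 5-(dec-9-en-1-ylsulfonyl)-1-phenyl-1H-tetrazole; 9 (3S,4S)-4-[(tert-butyldimethylsilyl)oxy]-3-(methoxymethoxy)nonanal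
Product: 14 tert-butyl{[(6S,7S,9E)-7-(methoxymethoxy)nonadeca-9,18-dien-6-yl]oxy}dimethylsilane, via potassium sulfonyl carbanion 13 (not isolated)
Conditions: 12, KN(SiMe3)2, DME, −60 °C; then 9, −60 °C → rt; NH4Cl aq.
Reagents that add atoms: none
Why: Julia–Kocienski olefination: 13 adds to 9, the alkoxide undergoes Smiles transfer of the tetrazole, and antiperiplanar loss of SO2 and tetrazololate forms C9=C10. The potassium counter-ion in a coordinating ether favours the open transition state that leads to the E alkene, and pre-formed 13 keeps the enolisable β-alkoxy aldehyde away from free base.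

Step 8
Reactants: 14 tert-butyl{[(6S,7S,9E)-7-(methoxymethoxy)nonadeca-9,18-dien-6-yl]oxy}dimethylsilane
Product: 15 (6S,7S,9E)-6-[(tert-butyldimethylsilyl)oxy]nonadeca-9,18-dien-7-ol
Conditions: Me2BBr, CH2Cl2, −78 °C; then NaHCO3 aq., THF
Reagents that add atoms: none
Why: Lewis-acid cleavage of an acetal-type ether: the boron bromide binds the methoxy oxygen and turns the acetal into a bromomethyl ether that hydrolyses on work-up. At −78 °C the hindered silyl ether and the alkenes should be left alone, and C7 is not touched, so its configuration is kept.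

Step 9
Reactants: 15 (6S,7S,9E)-6-[(tert-butyldimethylsilyl)oxy]nonadeca-9,18-dien-7-ol; 16 lauric acid (dodecanoic acid)
Product: 17 (6S,7S,9E)-6-[(tert-butyldimethylsilyl)oxy]nonadeca-9,18-dien-7-yl dodecanoate
Conditions: EDC·HCl, DMAP, CH2Cl2, rt
Reagents that add atoms: none
Why: Steglich esterification through the acylpyridinium ion; O7 is the only free hydroxyl and is acylated with retention at C7.

Step 10
Reactants: 17 (6S,7S,9E)-6-[(tert-butyldimethylsilyl)oxy]nonadeca-9,18-dien-7-yl dodecanoate
Product: 18 (6S,7S,9E)-6-hydroxynonadeca-9,18-dien-7-yl dodecanoate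
Conditions: HF·pyridine, pyridine, THF, 0 °C → rt
Reagents that add atoms: none
Why: Fluoride-driven desilylation in a weakly acidic, buffered medium, which avoids the alkoxide that would carry the acyl group from O7 to O6. The product should be taken into the next step without storage.

Step 11
Reactants: 18 (6S,7S,9E)-6-hydroxynonadeca-9,18-dien-7-yl dodecanoate
Product: 21 (2S,3S,5R)-5-[(1R)-1-hydroxydec-9-en-1-yl]-2-pentyloxolan-3-yl dodecanoate, via C6 perrhenate ester 19 (not isolated), via C10 oxorhenium alkoxide 20 (not isolated)
Conditions: Re2O7, (CF3CO)2O, THF, rt, then evaporation; 18, (CF3CO)2O (small excess), CH2Cl2, 0 °C → rt; NaHCO3 aq.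
Reagents that add atoms: dirhenium heptoxide, O=[Re](=O)(=O)O[Re](=O)(=O)=O (its oxo oxygen becomes the C10 hydroxyl oxygen by way of trifluoroacetyl perrhenate, O=C(O[Re](=O)(=O)=O)C(F)(F)F)
Why: Trifluoroacetyl perrhenate (heptavalent rhenium) exchanges its acyl group for the C6 hydroxyl of 18 to give the perrhenate ester 19. The O–Re=O unit of 19, held over the alkene by the C6–C7–C8 tether, then adds suprafacially to C9=C10: the ester oxygen bonds to C9 and an oxo oxygen to C10, giving the pentavalent rhenium alkoxide 20, which aqueous work-up hydrolyses to 21. The closest known reaction type is the perrhenate-mediated syn oxidative cyclisation of bishomoallylic alcohols to trans-2,5-disubstituted tetrahydrofuranyl carbinols. The tetrahydrofuran (O1, C6–C9) closes in a 5-exo mode. C9 is controlled by the chair-like transition state in which the pentyl group on C6 lies pseudo-equatorial and away from the oxo ligands, so that C10 ends trans to pentyl (9R); the C7 acyloxy group, cis to pentyl, is a poor donor for rhenium and ends on the face opposite to C10, so it should not redirect the metal. C10 is controlled by the E geometry of the alkene together with syn addition, which makes the O1–C9 and HO–C10 bonds threo (10R). The step needs site selectivity between two alkenes and two oxygen functions: only C9=C10 is within reach of the tethered metal, C18=C19 has no hydroxyl partner, and the ester oxygen cannot form a perrhenate.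

## Compound list

1 | hexanal | CCCCCC=O | starting material
2 | allyl methoxymethyl ether, 3-(methoxymethoxy)prop-1-ene | C=CCOCOC | starting material
3 | (Z)-3-(methoxymethoxy)allyllithium (not isolated) | [Li]C/C=C\OCOC | intermediate
4 | [(2Z)-3-(methoxymethoxy)prop-2-en-1-yl]bis(isopinocampheyl)borane, isopinocampheyl groups of the (−)-α-pinene series (not isolated) | COCO/C=C\CB([C@H]1C[C@H]2C[C@H](C2(C)C)[C@@H]1C)[C@H]1C[C@H]2C[C@H](C2(C)C)[C@@H]1C | intermediate
5 | (3S,4S)-3-(methoxymethoxy)non-1-en-4-ol | C=C[C@H](OCOC)[C@H](CCCCC)O | intermediate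
6 | tert-butyl{[(3S,4S)-3-(methoxymethoxy)non-1-en-4-yl]oxy}dimethylsilane | C=C[C@H](OCOC)[C@H](CCCCC)O[Si](C)(C)C(C)(C)C | intermediate
7 | 9-{(3S,4S)-4-[(tert-butyldimethylsilyl)oxy]-3-(methoxymethoxy)nonyl}-9-borabicyclo[3.3.1]nonane (not isolated) | B1(CC[C@H](OCOC)[C@H](CCCCC)O[Si](C)(C)C(C)(C)C)C2CCCC1CCC2 | intermediate
8 | (3S,4S)-4-[(tert-butyldimethylsilyl)oxy]-3-(methoxymethoxy)nonan-1-ol | OCC[C@H](OCOC)[C@H](CCCCC)O[Si](C)(C)C(C)(C)C | intermediate
9 | (3S,4S)-4-[(tert-butyldimethylsilyl)oxy]-3-(methoxymethoxy)nonanal | O=CC[C@H](OCOC)[C@H](CCCCC)O[Si](C)(C)C(C)(C)C | intermediate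
10 | dec-9-en-1-ol | C=CCCCCCCCCO | starting material
11 | 5-(dec-9-en-1-ylsulfanyl)-1-phenyl-1H-tetrazole | C=CCCCCCCCCSc1nnnn1-c1ccccc1 | intermediate
12 | 5-(dec-9-en-1-ylsulfonyl)-1-phenyl-1H-tetrazole | C=CCCCCCCCCS(=O)(=O)c1nnnn1-c1ccccc1 | intermediate
13 | potassium 1-[(1-phenyl-1H-tetrazol-5-yl)sulfonyl]dec-9-en-1-ide (not isolated) | [K+].C=CCCCCCCC[CH-]S(=O)(=O)c1nnnn1-c1ccccc1 | intermediate
14 | tert-butyl{[(6S,7S,9E)-7-(methoxymethoxy)nonadeca-9,18-dien-6-yl]oxy}dimethylsilane | C=CCCCCCCC/C=C/C[C@H](OCOC)[C@H](CCCCC)O[Si](C)(C)C(C)(C)C | intermediate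
15 | (6S,7S,9E)-6-[(tert-butyldimethylsilyl)oxy]nonadeca-9,18-dien-7-ol | C=CCCCCCCC/C=C/C[C@H](O)[C@H](CCCCC)O[Si](C)(C)C(C)(C)C | intermediate
16 | lauric acid (dodecanoic acid) | CCCCCCCCCCCC(=O)O | starting material
17 | (6S,7S,9E)-6-[(tert-butyldimethylsilyl)oxy]nonadeca-9,18-dien-7-yl dodecanoate | C=CCCCCCCC/C=C/C[C@H](OC(=O)CCCCCCCCCCC)[C@H](CCCCC)O[Si](C)(C)C(C)(C)C | intermediate
18 | (6S,7S,9E)-6-hydroxynonadeca-9,18-dien-7-yl dodecanoate | C=CCCCCCCC/C=C/C[C@H](OC(=O)CCCCCCCCCCC)[C@H](CCCCC)O | intermediate
19 | (6S,7S,9E)-7-(dodecanoyloxy)nonadeca-9,18-dien-6-yl perrhenate, heptavalent rhenium (not isolated) | C=CCCCCCCC/C=C/C[C@H](OC(=O)CCCCCCCCCCC)[C@H](CCCCC)O[Re](=O)(=O)=O | intermediate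
20 | dioxorhenium alkoxide at O10 of 21, pentavalent rhenium (not isolated) | C=CCCCCCCC[C@@H](O[Re](=O)=O)[C@H]1C[C@H](OC(=O)CCCCCCCCCCC)[C@H](CCCCC)O1 | intermediate
21 | (2S,3S,5R)-5-[(1R)-1-hydroxydec-9-en-1-yl]-2-pentyloxolan-3-yl dodecanoate, that is (6S,7S,9R,10R)-6,9-epoxy-10-hydroxynonadec-18-en-7-yl dodecanoate | C=CCCCCCCC[C@@H](O)[C@H]1C[C@H](OC(=O)CCCCCCCCCCC)[C@H](CCCCC)O1 | target

## Step count and least certain steps

Total step count: 11 steps. Longest linear sequence: 9 steps (steps 1–4 and 7–11, from 1 and 2 to 21); the sulfone branch (steps 5 and 6) joins at step 7.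

Step 11 (key step).
- What may go wrong: the acyl group can shift from O7 to the free O6 in the acidic medium before the perrhenate ester forms, O6 can be capped as a trifluoroacetate, and facial selectivity can erode because the cis C6/C7 substituents cannot both lie pseudo-equatorial in the cyclisation transition state.
- Fallback, setting out from 9 and returning at 21. It builds the ring by a cobalt-catalysed aerobic cyclisation and the carbinol by chelation-controlled addition. Wittig methylenation of 9 (Ph3P=CH2, THF) gives tert-butyl{[(4S,5S)-4-(methoxymethoxy)dec-1-en-5-yl]oxy}dimethylsilane F1. Bu4NF frees (4S,5S)-4-(methoxymethoxy)dec-1-en-5-ol F2. Aerobic oxidative cyclisation with Co(modp)2 (divalent cobalt; modp = 1-morpholinocarbamoyl-4,4-dimethylpentane-1,3-dionate; O2, t-BuOOH, i-PrOH, 55 °C) should close the trans ring to [(2R,4S,5S)-4-(methoxymethoxy)-5-pentyloxolan-2-yl]methanol F3. Dess–Martin oxidation gives (2R,4S,5S)-4-(methoxymethoxy)-5-pentyloxolane-2-carbaldehyde F4. Non-8-enylmagnesium bromide with MgBr2·OEt2 (CH2Cl2, −78 °C) should add under chelation between the aldehyde and ring oxygens to give the threo carbinol (6S,7S,9R,10R)-6,9-epoxy-7-(methoxymethoxy)nonadec-18-en-10-ol F5. t-BuPh2SiCl and imidazole give tert-butyl{[(6S,7S,9R,10R)-6,9-epoxy-7-(methoxymethoxy)nonadec-18-en-10-yl]oxy}diphenylsilane F6. ZnBr2 and n-PrSH cleave the acetal to (6S,7S,9R,10R)-10-[(tert-butyldiphenylsilyl)oxy]-6,9-epoxynonadec-18-en-7-ol F7. Steglich esterification with 16 gives (6S,7S,9R,10R)-10-[(tert-butyldiphenylsilyl)oxy]-6,9-epoxynonadec-18-en-7-yl dodecanoate F8. Bu4NF buffered with acetic acid removes the silyl group and gives 21.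

Step 8.
- What may go wrong: partial loss of the silyl ether on O6 during acetal cleavage, or incomplete cleavage, would leave mixtures that cannot be acylated selectively at O7.
- Fallback, setting out from 14 and returning at 21. It removes the silyl group instead and moves the acylation behind the ring closure. Bu4NF gives (6S,7S,9E)-7-(methoxymethoxy)nonadeca-9,18-dien-6-ol F9. The CF3CO2ReO3 cyclisation of step 11, applied to F9, should give (6S,7S,9R,10R)-6,9-epoxy-7-(methoxymethoxy)nonadec-18-en-10-ol F5. This is carried on as above through the C10 tert-butyldiphenylsilyl ether F6, the C7 alcohol F7 and the C7 laurate F8 to 21. In this order the acetal is cleaved beside the more robust diphenylsilyl ether.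

Step 7.
- What may go wrong: incomplete E selectivity, because an unbranched sulfone and an α-unbranched aldehyde offer little steric bias, and base-induced β-elimination of the C7 oxygen from 9. Any Z alkene would end as the C10 epimer of 21.
- Fallback, setting out from 9 and returning at 14. It makes the alkene by stereospecific reduction of an alkyne. Ohira–Bestmann homologation (dimethyl (1-diazo-2-oxopropyl)phosphonate, K2CO3, MeOH) gives tert-butyl{[(4S,5S)-4-(methoxymethoxy)dec-1-yn-5-yl]oxy}dimethylsilane F10. n-BuLi, then 9-bromonon-1-ene (THF, DMPU), gives tert-butyl{[(6S,7S)-7-(methoxymethoxy)nonadec-18-en-9-yn-6-yl]oxy}dimethylsilane F11. Sodium in liquid NH3 (THF, −78 to −33 °C) should reduce the alkyne to the E alkene only and leave the isolated vinyl group, giving 14.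

## Further compounds

F1 | step 11 | tert-butyl{[(4S,5S)-4-(methoxymethoxy)dec-1-en-5-yl]oxy}dimethylsilane | C=CC[C@H](OCOC)[C@H](CCCCC)O[Si](C)(C)C(C)(C)C
F2 | step 11 | (4S,5S)-4-(methoxymethoxy)dec-1-en-5-ol | C=CC[C@H](OCOC)[C@H](CCCCC)O
F3 | step 11 | [(2R,4S,5S)-4-(methoxymethoxy)-5-pentyloxolan-2-yl]methanol | OC[C@H]1C[C@H](OCOC)[C@H](CCCCC)O1
F4 | step 11 | (2R,4S,5S)-4-(methoxymethoxy)-5-pentyloxolane-2-carbaldehyde | O=C[C@H]1C[C@H](OCOC)[C@H](CCCCC)O1
F5 | step 11 | (6S,7S,9R,10R)-6,9-epoxy-7-(methoxymethoxy)nonadec-18-en-10-ol | C=CCCCCCCC[C@@H](O)[C@H]1C[C@H](OCOC)[C@H](CCCCC)O1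
F6 | step 11 | tert-butyl{[(6S,7S,9R,10R)-6,9-epoxy-7-(methoxymethoxy)nonadec-18-en-10-yl]oxy}diphenylsilane | C=CCCCCCCC[C@@H](O[Si](c1ccccc1)(c1ccccc1)C(C)(C)C)[C@H]1C[C@H](OCOC)[C@H](CCCCC)O1
F7 | step 11 | (6S,7S,9R,10R)-10-[(tert-butyldiphenylsilyl)oxy]-6,9-epoxynonadec-18-en-7-ol | C=CCCCCCCC[C@@H](O[Si](c1ccccc1)(c1ccccc1)C(C)(C)C)[C@H]1C[C@H](O)[C@H](CCCCC)O1
F8 | step 11 | (6S,7S,9R,10R)-10-[(tert-butyldiphenylsilyl)oxy]-6,9-epoxynonadec-18-en-7-yl dodecanoate | C=CCCCCCCC[C@@H](O[Si](c1ccccc1)(c1ccccc1)C(C)(C)C)[C@H]1C[C@H](OC(=O)CCCCCCCCCCC)[C@H](CCCCC)O1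
F9 | step 8 | (6S,7S,9E)-7-(methoxymethoxy)nonadeca-9,18-dien-6-ol | C=CCCCCCCC/C=C/C[C@H](OCOC)[C@H](CCCCC)O
F10 | step 7 | tert-butyl{[(4S,5S)-4-(methoxymethoxy)dec-1-yn-5-yl]oxy}dimethylsilane | C#CC[C@H](OCOC)[C@H](CCCCC)O[Si](C)(C)C(C)(C)C
F11 | step 7 | tert-butyl{[(6S,7S)-7-(methoxymethoxy)nonadec-18-en-9-yn-6-yl]oxy}dimethylsilane | C=CCCCCCCCC#CC[C@H](OCOC)[C@H](CCCCC)O[Si](C)(C)C(C)(C)C
A1 | alternative 1 | (3S,5R,6R)-6-[(4-methoxybenzyl)oxy]pentadeca-1,14-diene-3,5-diol | C=CCCCCCCC[C@@H](OCc1ccc(OC)cc1)[C@H](O)C[C@H](O)C=C
A2 | alternative 1 | (3aS,5R,6aS)-5-{(1R)-1-[(4-methoxybenzyl)oxy]dec-9-en-1-yl}tetrahydrofuro[3,2-b]furan-2(3H)-one | C=CCCCCCCC[C@@H](OCc1ccc(OC)cc1)[C@H]1C[C@@H]2OC(=O)C[C@@H]2O1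
A3 | alternative 2 | (6E,9R,10R)-10-[(tert-butyldiphenylsilyl)oxy]nonadeca-6,18-dien-9-ol | C=CCCCCCCC[C@@H](O[Si](c1ccccc1)(c1ccccc1)C(C)(C)C)[C@H](O)C/C=C/CCCCC
A4 | alternative 2 | tert-butyl{[(6S,7R,9R,10R)-6,9-epoxy-7-iodononadec-18-en-10-yl]oxy}diphenylsilane | C=CCCCCCCC[C@@H](O[Si](c1ccccc1)(c1ccccc1)C(C)(C)C)[C@H]1C[C@@H](I)[C@H](CCCCC)O1
A5 | alternative 3 | (2S,3S)-3-(methoxymethoxy)-6-(non-8-en-1-yl)-2-pentyl-3,4-dihydro-2H-pyran | C=CCCCCCCCC1=CC[C@H](OCOC)[C@H](CCCCC)O1
A6 | alternative 3 | 1-[(2R,4S,5S)-4-(methoxymethoxy)-5-pentyloxolan-2-yl]dec-9-en-1-one | C=CCCCCCCCC(=O)[C@H]1C[C@H](OCOC)[C@H](CCCCC)O1
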